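The cyclopentenone ring is disconnected between C8, the ring carbon that carries the dienylidene chain next to the C9 ketone, and C12, the tertiary carbinol carbon (prostanoid numbering). The key step is a dirhodium-carbenoid 1,5-insertion: the diazo carbon of an acyclic α-diazo-β-ketophosphonate (C8) inserts into the C12–H bond of a silyl-protected secondary carbinol, which closes the five-membered ring and turns an easily made secondary stereocentre into the fully substituted C12 with retention. It exploits the 1,5 relationship of C8 and the oxygen-activated C12–H across the C9 ketone. The phosphonate left on C8 then builds the C7=C8 alkene by olefination; the C10 chlorine and the C10=C11 alkene follow.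

Key step: step 6

Remark: positions are named by prostanoid numbering (C1 = ester carbon, C8–C12 = ring, C13–C20 = octenyl chain). The spatial arrangement at C12 is the same from 2 to 19; the CIP descriptor changes only because substituent priorities change.
Assumption: compounds 1, 2, 5, 11 and 12 are taken as commercial.

Step 1
Reactants: 1 hept-1-yne; 2 (S)-epichlorohydrin
Product: 4 (2S)-2-(oct-2-yn-1-yl)oxirane, via (2S)-1-chlorodec-4-yn-2-ol 3 (not isolated)
Conditions: n-BuLi, THF, −78 °C; BF3·OEt2, then 2, −78 °C; then aq. NaOH, MeOH, 0 °C to rt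
Reagents that add atoms: none
Why: Alkynyllithium opening of the BF3-activated epoxide at its CH2 terminus (SN2, no direct chloride displacement at −78 °C, which would give the enantiomer) and base-induced Williamson closure of the chlorohydrin give the new epoxide; the C–O bond at the stereocentre is never broken, so the configuration of 2 is carried into 4.

Step 2
Reactants: 4 (2S)-2-(oct-2-yn-1-yl)oxirane; 5 dimethyl (2-oxopropyl)phosphonate
Product: 6 dimethyl [(5R)-5-hydroxy-2-oxotridec-7-yn-1-yl]phosphonate
Conditions: 5, NaH, THF, 0 °C; n-BuLi, −78 to 0 °C; then 4, −78 °C to rt; aq. NH4Cl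
Reagents that add atoms: none
Why: γ-Alkylation of a β-ketophosphonate dianion, whose more basic terminal carbanion opens the epoxide at the unsubstituted carbon (SN2), so the carbinol centre is untouched; 6 may equilibrate with its cyclic hemiketal.

Step 3
Reactants: 6 dimethyl [(5R)-5-hydroxy-2-oxotridec-7-yn-1-yl]phosphonate
Product: 7 dimethyl [(5R)-2-oxo-5-[(triethylsilyl)oxy]tridec-7-yn-1-yl]phosphonate
Conditions: Et3SiCl, imidazole, DMF, 0 °C to rt
Reagents that add atoms: chlorotriethylsilane, CC[Si](Cl)(CC)CC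
Why: Silyl ether formation at the secondary alcohol drains the open-chain form from the hemiketal equilibrium and masks the OH against O–H insertion in step 6.

Step 4
Reactants: 7 dimethyl [(5R)-2-oxo-5-[(triethylsilyl)oxy]tridec-7-yn-1-yl]phosphonate
Product: 8 dimethyl [(5R,7Z)-2-oxo-5-[(triethylsilyl)oxy]tridec-7-en-1-yl]phosphonate
Conditions: H2 (1 atm), Pd/CaCO3 poisoned with Pb(OAc)2 (Lindlar catalyst), quinoline, EtOAc, rt
Reagents that add atoms: none
Why: Lindlar semi-hydrogenation adds H2 syn to the alkyne and stops at the Z-alkene; ketone, phosphonate and silyl ether are inert.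

Step 5
Reactants: 8 dimethyl [(5R,7Z)-2-oxo-5-[(triethylsilyl)oxy]tridec-7-en-1-yl]phosphonate
Product: 9 dimethyl [(5R,7Z)-1-diazo-2-oxo-5-[(triethylsilyl)oxy]tridec-7-en-1-yl]phosphonate
Conditions: 4-acetamidobenzenesulfonyl azide, DBU, MeCN, 0 °C to rt
Reagents that add atoms: 4-acetamidobenzenesulfonyl azide, CC(=O)Nc1ccc(cc1)S(=O)(=O)N=[N+]=[N-]
Why: Regitz diazo transfer to the doubly activated methylene of the β-ketophosphonate; the silyl ether is not β to the carbanion, so it is not at risk.

Step 6
Reactants: 9 dimethyl [(5R,7Z)-1-diazo-2-oxo-5-[(triethylsilyl)oxy]tridec-7-en-1-yl]phosphonate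
Product: 10 dimethyl {(2R)-2-[(2Z)-oct-2-en-1-yl]-5-oxo-2-[(triethylsilyl)oxy]cyclopentyl}phosphonate (C1 epimer mixture)
Conditions: Rh2(OAc)4 (2 mol %), benzene, 80 °C, slow addition of 9 (high dilution)
Reagents that add atoms: none
Why: Rh2(OAc)4 expels N2 from 9 to give an electrophilic acceptor/acceptor rhodium carbenoid at C8, which inserts into the C12–H bond through a concerted, asynchronous three-centre (hydride-shift-like) transition state. The closest known reaction type is the dirhodium-catalysed intramolecular 1,5-C–H insertion of α-diazo-β-ketophosphonates and β-ketoesters to 2-substituted cyclopentanones. The cyclopentanone ring (C8–C9–C10–C11–C12) closes in the 1,5 mode through a five-membered chair-like transition state, and C12–H is the only C–H bond placed 1,5 to C8. The new fully substituted stereocentre C12 is controlled by the (5R) carbinol centre of 9 itself, because insertion goes with retention at the C–H carbon; the C8 centre formed at the same time is of no consequence, as step 8 removes it. The step needs selectivity for C12–H over cyclopropanation of the Z-alkene, insertion into allylic C13–H and ylide formation at the ether oxygen; this should be secured by the oxygen lone-pair activation of the tertiary C12–H, by the unfavourable seven- and six-membered modes of the competing reactions and by the bulky, weakly basic silyl ether oxygen.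

Step 7
Reactants: 11 methyl hex-5-enoate; 12 (E)-but-2-enal
Product: 13 methyl (5E)-7-oxohept-5-enoate
Conditions: second-generation Grubbs catalyst (H2IMes)(PCy3)Cl2Ru=CHPh (2 mol %), 12 in excess, CH2Cl2, 40 °C
Reagents that add atoms: none
Why: Olefin cross-metathesis of a terminal alkene with excess crotonaldehyde should give the E-enal, driven by loss of propene.

Step 8
Reactants: 10 dimethyl {(2R)-2-[(2Z)-oct-2-en-1-yl]-5-oxo-2-[(triethylsilyl)oxy]cyclopentyl}phosphonate; 13 methyl (5E)-7-oxohept-5-enoate
Product: 14 methyl (5E,7E)-7-{(2R)-2-[(2Z)-oct-2-en-1-yl]-5-oxo-2-[(triethylsilyl)oxy]cyclopentylidene}hept-5-enoate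
Conditions: NaH, THF, 0 °C; then 13, 0 °C to rt
Reagents that add atoms: none
Why: Horner–Wadsworth–Emmons olefination of the cyclic β-ketophosphonate anion with the enal (1,2-addition, then syn-elimination of phosphate) should give mainly the exocyclic E-alkene with the chain anti to the C9 carbonyl, and it erases the C8 stereocentre.

Step 9
Reactants: 14 methyl (5E,7E)-7-{(2R)-2-[(2Z)-oct-2-en-1-yl]-5-oxo-2-[(triethylsilyl)oxy]cyclopentylidene}hept-5-enoate
Product: 15 methyl (5E,7E)-7-{(5S)-5-[(2Z)-oct-2-en-1-yl]-2-oxo-5-[(triethylsilyl)oxy]cyclopent-3-en-1-ylidene}hept-5-enoate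
Conditions: LiN(iPr)2, THF, −78 °C; then PhS(Cl)=NtBu, −78 °C
Reagents that add atoms: none
Why: Kinetic deprotonation of the ketone can only occur at C10 (C8 carries no hydrogen), and the enolate is dehydrogenated by the sulfinimidoyl chloride through S-attack and syn-elimination (Mukaiyama dehydrogenation), which leaves C12 untouched.

Step 10
Reactants: 15 methyl (5E,7E)-7-{(5S)-5-[(2Z)-oct-2-en-1-yl]-2-oxo-5-[(triethylsilyl)oxy]cyclopent-3-en-1-ylidene}hept-5-enoate
Product: 16 methyl (5E,7E)-7-{(4R)-4-[(2Z)-oct-2-en-1-yl]-2-oxo-4-[(triethylsilyl)oxy]-6-oxabicyclo[3.1.0]hexan-3-ylidene}hept-5-enoate (epoxide diastereomer mixture)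
Conditions: 30% aq. H2O2, NaOH (cat.), MeOH, −20 to 0 °C
Reagents that add atoms: hydrogen peroxide, OO
Why: Weitz–Scheffer nucleophilic epoxidation, in which hydroperoxide should add to C11 of the disubstituted endocyclic enone in preference to the trisubstituted exocyclic dienone and ignores the isolated Z-alkene; both epoxide diastereomers converge in step 11, so facial selectivity is irrelevant.

Step 11
Reactants: 16 methyl (5E,7E)-7-{(4R)-4-[(2Z)-oct-2-en-1-yl]-2-oxo-4-[(triethylsilyl)oxy]-6-oxabicyclo[3.1.0]hexan-3-ylidene}hept-5-enoate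
Product: 19 methyl (5E,7E)-7-{(5S)-3-chloro-5-hydroxy-5-[(2Z)-oct-2-en-1-yl]-2-oxocyclopent-3-en-1-ylidene}hept-5-enoate, via C10-chloro C11-hydroxy ketone 17 (not isolated), via O-triethylsilyl chloro dienone 18 (not isolated)
Conditions: conc. aq. HCl, THF, 0 °C to rt
Reagents that add atoms: hydrogen chloride, Cl
Why: Acid-mediated opening of the α,β-epoxy ketone by chloride at C10, dehydration of the β-hydroxy-α-chloro ketone to the α-chloroenone and acidic hydrolysis of the silyl ether; C12 cannot ionise because the cation would sit next to the electron-poor cross-conjugated dienone, so its configuration is kept.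

Compound list
1 | hept-1-yne | CCCCCC#C | starting material
2 | (S)-epichlorohydrin, (2S)-2-(chloromethyl)oxirane | ClC[C@@H]1CO1 | starting material
3 | (2S)-1-chlorodec-4-yn-2-ol | ClC[C@@H](O)CC#CCCCCC | intermediate
4 | (2S)-2-(oct-2-yn-1-yl)oxirane | CCCCCC#CC[C@H]1CO1 | intermediate
5 | dimethyl (2-oxopropyl)phosphonate | CC(=O)CP(=O)(OC)OC | starting material
6 | dimethyl [(5R)-5-hydroxy-2-oxotridec-7-yn-1-yl]phosphonate | COP(=O)(OC)CC(=O)CC[C@@H](O)CC#CCCCCC | intermediate
7 | dimethyl [(5R)-2-oxo-5-[(triethylsilyl)oxy]tridec-7-yn-1-yl]phosphonate | COP(=O)(OC)CC(=O)CC[C@@H](O[Si](CC)(CC)CC)CC#CCCCCC | intermediate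
8 | dimethyl [(5R,7Z)-2-oxo-5-[(triethylsilyl)oxy]tridec-7-en-1-yl]phosphonate | COP(=O)(OC)CC(=O)CC[C@@H](O[Si](CC)(CC)CC)C/C=C\CCCCC | intermediate
9 | dimethyl [(5R,7Z)-1-diazo-2-oxo-5-[(triethylsilyl)oxy]tridec-7-en-1-yl]phosphonate | COP(=O)(OC)C(=[N+]=[N-])C(=O)CC[C@@H](O[Si](CC)(CC)CC)C/C=C\CCCCC | intermediate
10 | dimethyl {(2R)-2-[(2Z)-oct-2-en-1-yl]-5-oxo-2-[(triethylsilyl)oxy]cyclopentyl}phosphonate (C1 epimer mixture) | COP(=O)(OC)C1C(=O)CC[C@@]1(O[Si](CC)(CC)CC)C/C=C\CCCCC | intermediate
11 | methyl hex-5-enoate | COC(=O)CCCC=C | starting material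
12 | (E)-but-2-enal (crotonaldehyde) | C/C=C/C=O | starting material
13 | methyl (5E)-7-oxohept-5-enoate | COC(=O)CCC/C=C/C=O | intermediate
14 | methyl (5E,7E)-7-{(2R)-2-[(2Z)-oct-2-en-1-yl]-5-oxo-2-[(triethylsilyl)oxy]cyclopentylidene}hept-5-enoate | CCCCC/C=C\C[C@]1(O[Si](CC)(CC)CC)CCC(=O)/C1=C/C=C/CCCC(=O)OC | intermediate
15 | methyl (5E,7E)-7-{(5S)-5-[(2Z)-oct-2-en-1-yl]-2-oxo-5-[(triethylsilyl)oxy]cyclopent-3-en-1-ylidene}hept-5-enoate | CCCCC/C=C\C[C@]1(O[Si](CC)(CC)CC)C=CC(=O)/C1=C/C=C/CCCC(=O)OC | intermediate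
16 | methyl (5E,7E)-7-{(4R)-4-[(2Z)-oct-2-en-1-yl]-2-oxo-4-[(triethylsilyl)oxy]-6-oxabicyclo[3.1.0]hexan-3-ylidene}hept-5-enoate (epoxide diastereomer mixture) | CCCCC/C=C\C[C@]1(O[Si](CC)(CC)CC)C2OC2C(=O)/C1=C/C=C/CCCC(=O)OC | intermediate
17 | methyl (5E,7E)-7-{(2R)-4-chloro-3-hydroxy-2-[(2Z)-oct-2-en-1-yl]-5-oxo-2-[(triethylsilyl)oxy]cyclopentylidene}hept-5-enoate (diastereomer mixture) | CCCCC/C=C\C[C@]1(O[Si](CC)(CC)CC)C(O)C(Cl)C(=O)/C1=C/C=C/CCCC(=O)OC | intermediate
18 | methyl (5E,7E)-7-{(5S)-3-chloro-5-[(2Z)-oct-2-en-1-yl]-2-oxo-5-[(triethylsilyl)oxy]cyclopent-3-en-1-ylidene}hept-5-enoate | CCCCC/C=C\C[C@]1(O[Si](CC)(CC)CC)C=C(Cl)C(=O)/C1=C/C=C/CCCC(=O)OC | intermediate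
19 | methyl (5E,7E)-7-{(5S)-3-chloro-5-hydroxy-5-[(2Z)-oct-2-en-1-yl]-2-oxocyclopent-3-en-1-ylidene}hept-5-enoate | CCCCC/C=C\C[C@]1(O)C=C(Cl)C(=O)/C1=C/C=C/CCCC(=O)OC | target

Total step count: 11.
Longest linear sequence: 10 steps (steps 1–6 and 8–11, from 1 and 2 to 19); step 7 is a one-step side branch.

Steps most likely to fail

Step 6 (key step). The carbenoid may be diverted before it reaches C12–H, by capture at the cis-alkene through the seven-membered mode or by insertion into the allylic C13–H bonds. The fallback moves the ring closure ahead of the semi-hydrogenation, so that the side chain is a linear alkyne that cannot fold back onto C8 and whose propargylic C–H bonds are less hydridic. It sets out from 7: diazo transfer (4-acetamidobenzenesulfonyl azide, DBU, MeCN) should give dimethyl [(5R)-1-diazo-2-oxo-5-[(triethylsilyl)oxy]tridec-7-yn-1-yl]phosphonate F1. Rh2(OAc)4 in benzene at 80 °C should then close the ring by the same 1,5-insertion to dimethyl {(2R)-2-(oct-2-yn-1-yl)-5-oxo-2-[(triethylsilyl)oxy]cyclopentyl}phosphonate F2. Semi-hydrogenation of F2 (H2, Pd/CaCO3 poisoned with Pb(OAc)2, quinoline) comes back to the route at 10.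

Step 8. The hindered, fully substituted phosphonate carbanion may add too slowly to the enal, so that E1cB loss of triethylsilanolate from C12 (which would erase the stereocentre) or erosion of the alkene geometry takes over. The fallback introduces the C10=C11 alkene before the olefination, because β-elimination from the enone phosphonate anion would have to form a cyclopentadienone. It sets out from 10: the dianion (NaH, then LiN(iPr)2, THF, −78 °C) is treated with PhS(Cl)=NtBu, which should dehydrogenate at C10–C11 and give dimethyl {(5S)-5-[(2Z)-oct-2-en-1-yl]-2-oxo-5-[(triethylsilyl)oxy]cyclopent-3-en-1-yl}phosphonate F3. Olefination of F3 with 13 (NaH, THF) comes back to the route at 15.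

Step 10. Hydroperoxide may add to the exocyclic dienone (at C7 or C5) or hydrolyse the ester, so that chlorine is not delivered cleanly to C10. The fallback introduces chlorine and unsaturation by enolate chemistry, where C10 is the only enolisable carbon of the ketone. It sets out from 14: LiN(iPr)2 and then N-chlorosuccinimide (THF, −78 °C) should give methyl (5E,7E)-7-{(2S)-4-chloro-2-[(2Z)-oct-2-en-1-yl]-5-oxo-2-[(triethylsilyl)oxy]cyclopentylidene}hept-5-enoate F4. A second enolisation of F4 and treatment with PhS(Cl)=NtBu should give the silyl-protected chloro dienone, which comes back to the route at 18; HF·pyridine (THF, 0 °C) would then desilylate 18 to 19.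

Further compounds
F1 | step 6 | dimethyl [(5R)-1-diazo-2-oxo-5-[(triethylsilyl)oxy]tridec-7-yn-1-yl]phosphonate | COP(=O)(OC)C(=[N+]=[N-])C(=O)CC[C@@H](O[Si](CC)(CC)CC)CC#CCCCCC
F2 | step 6 | dimethyl {(2R)-2-(oct-2-yn-1-yl)-5-oxo-2-[(triethylsilyl)oxy]cyclopentyl}phosphonate (C1 epimer mixture) | COP(=O)(OC)C1C(=O)CC[C@@]1(O[Si](CC)(CC)CC)CC#CCCCCC
F3 | step 8 | dimethyl {(5S)-5-[(2Z)-oct-2-en-1-yl]-2-oxo-5-[(triethylsilyl)oxy]cyclopent-3-en-1-yl}phosphonate (C1 epimer mixture) | COP(=O)(OC)C1C(=O)C=C[C@@]1(O[Si](CC)(CC)CC)C/C=C\CCCCC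
F4 | step 10 | methyl (5E,7E)-7-{(2S)-4-chloro-2-[(2Z)-oct-2-en-1-yl]-5-oxo-2-[(triethylsilyl)oxy]cyclopentylidene}hept-5-enoate (C4 epimer mixture) | CCCCC/C=C\C[C@]1(O[Si](CC)(CC)CC)CC(Cl)C(=O)/C1=C/C=C/CCCC(=O)OC
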